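## Retrosynthetic overview

1. The target comes from one global fluoride deprotection of a fully masked precursor (2-(trimethylsilyl)ethyl ester, aryl silyl ether, two alkyl silyl ethers).
2. The E-enone comes from dehydration of a β-hydroxy ketone. That ketol is made by the key intermolecular crossed aldol addition (C5–C6 bond of the octenyl chain) of the kinetic lithium enolate of an aryl-tethered (S)-α-methyl methyl ketone to 2-methyl-2-(triethylsilyloxy)propanal.
3. The aryl–CH2CH2 bond comes from a B-alkyl Suzuki–Miyaura coupling of an aryl bromide with the 9-BBN adduct of PMB-protected (2R,3S)-3-methylpent-4-en-2-ol. Its C3 stereocentre comes from a Brown (E)-crotylboration of acetaldehyde.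
4. The hydroxyprenyl arm comes from O-allylation and aromatic Claisen rearrangement of methyl 3-bromo-4-hydroxybenzoate, then cross-metathesis with methacrolein and Luche reduction.
5. No ring is formed: the benzene ring is bought with bromine, hydroxyl and carboxyl already in place.

Abbreviations: TMSE = 2-(trimethylsilyl)ethyl; TIPS = triisopropylsilyl; TBS = tert-butyldimethylsilyl; TES = triethylsilyl; PMB = 4-methoxybenzyl; Ipc = isopinocampheyl from (+)-α-pinene; TASF = tris(dimethylamino)sulfonium difluorotrimethylsilicate.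

Assumption: the carbinol carbon created in the aldol step is carried as a mixture of epimers, because the following elimination removes it; LiN(i-Pr)2 and (−)-Ipc2BOMe are used as bought.

## Route

Step 1
Reactants: 1 methyl 3-bromo-4-hydroxybenzoate; 2 allyl bromide
Product: 3 methyl 3-bromo-4-(prop-2-enyloxy)benzoate
Conditions: K2CO3, DMF, rt → 60 °C
Reagents that add atoms: none
Why: Williamson O-alkylation of the acidic phenol with an allylic bromide is clean and leaves the ester alone.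

Step 2
Reactants: 3 methyl 3-bromo-4-(prop-2-enyloxy)benzoate
Product: 5 methyl 3-bromo-4-hydroxy-5-(prop-2-enyl)benzoate, via Claisen dienone 4 (not isolated)
Conditions: PhNEt2, 200 °C, sealed tube
Reagents that add atoms: none
Why: Aromatic Claisen rearrangement: the [3,3]-sigmatropic shift can end only at the single unsubstituted ortho carbon (the other bears Br, the para position the ester) and dienone 4 tautomerises to the phenol.

Step 3
Reactants: 5 methyl 3-bromo-4-hydroxy-5-(prop-2-enyl)benzoate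
Product: 6 3-bromo-4-hydroxy-5-(prop-2-enyl)benzoic acid
Conditions: NaOH, MeOH/H2O, 70 °C; then aq. HCl
Reagents that add atoms: sodium hydroxide, [Na+].[OH-]
Why: Saponification (acyl substitution by hydroxide) is done here because a methyl ester could not be removed at the end without harming the enone, and the allyl group and aryl bromide are inert to aqueous base.

Step 4
Reactants: 6 3-bromo-4-hydroxy-5-(prop-2-enyl)benzoic acid
Product: 7 TMSE 3-bromo-4-hydroxy-5-(prop-2-enyl)benzoate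
Conditions: Me3SiCH2CH2OH (3 equiv), DCC, DMAP (cat.), CH2Cl2, 0 °C → rt
Reagents that add atoms: 2-(trimethylsilyl)ethanol, C[Si](C)(C)CCO
Why: Steglich esterification: the carbodiimide-activated acid is intercepted by the excess primary alcohol much faster than by the hindered, weakly nucleophilic 2,6-disubstituted phenol, giving a fluoride-cleavable ester.

Step 5
Reactants: 7 TMSE 3-bromo-4-hydroxy-5-(prop-2-enyl)benzoate
Product: 8 TMSE 3-bromo-5-(prop-2-enyl)-4-(TIPS-oxy)benzoate
Conditions: TIPSOTf, 2,6-lutidine, CH2Cl2, 0 °C → rt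
Reagents that add atoms: triisopropylsilyl trifluoromethanesulfonate, CC(C)[Si](OS(=O)(=O)C(F)(F)F)(C(C)C)C(C)C
Why: Silylation of the phenol with a silyl triflate and a hindered pyridine base gives a bulky TIPS ether that withstands the aqueous base of the later coupling yet falls to fluoride.

Step 6
Reactants: 8 TMSE 3-bromo-5-(prop-2-enyl)-4-(TIPS-oxy)benzoate; 9 methacrolein
Product: 10 TMSE 3-bromo-5-[(2E)-3-methyl-4-oxobut-2-enyl]-4-(TIPS-oxy)benzoate
Conditions: second-generation Grubbs catalyst (5 mol %), 9 (10 equiv), CH2Cl2, 40 °C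
Reagents that add atoms: none
Why: Olefin cross-metathesis of a terminal alkene with excess methacrolein, which does not homodimerise, gives the trisubstituted enal as the thermodynamically favoured E isomer.

Step 7
Reactants: 10 TMSE 3-bromo-5-[(2E)-3-methyl-4-oxobut-2-enyl]-4-(TIPS-oxy)benzoate
Product: 11 TMSE 3-bromo-5-[(2E)-4-hydroxy-3-methylbut-2-enyl]-4-(TIPS-oxy)benzoate
Conditions: NaBH4, CeCl3·7H2O, MeOH, −20 °C
Reagents that add atoms: none
Why: Luche 1,2-reduction touches only the aldehyde, so the E geometry, the ester and the aryl bromide are kept.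

Step 8
Reactants: 11 TMSE 3-bromo-5-[(2E)-4-hydroxy-3-methylbut-2-enyl]-4-(TIPS-oxy)benzoate
Product: 12 TMSE 3-bromo-5-[(2E)-4-(TBS-oxy)-3-methylbut-2-enyl]-4-(TIPS-oxy)benzoate
Conditions: TBSCl, imidazole, DMF, rt
Reagents that add atoms: tert-butyldimethylsilyl chloride, CC(C)(C)[Si](C)(C)Cl
Why: Standard silylation of a primary alcohol with an imidazole-activated silyl chloride masks the allylic alcohol through the organometallic steps.

Step 9
Reactants: 13 (E)-but-2-ene; 14 acetaldehyde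
Product: 19 (2R,3S)-3-methylpent-4-en-2-ol, via (E)-crotylpotassium 15 (not isolated), via potassium methoxyborate 16 (not isolated), via (E)-crotylborane 17 (not isolated), via borinate ester 18 (not isolated)
Conditions: KOt-Bu, n-BuLi, THF, −78 → −45 °C; (−)-Ipc2BOMe, −78 °C; BF3·OEt2; then 14, −78 °C; NaOH, H2O2, 0 °C → rt; distil
Reagents that add atoms: none
Why: Brown asymmetric crotylboration (a carbonyl allylation): the closed chair transition state turns the E geometry of the crotylborane into the anti relationship while the (+)-α-pinene-derived Ipc groups direct attack to the Si face of acetaldehyde, setting 2R and 3S, the latter being the only stereocentre of the target.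

Step 10
Reactants: 19 (2R,3S)-3-methylpent-4-en-2-ol
Product: 20 1-methoxy-4-({[(2R,3S)-3-methylpent-4-en-2-yl]oxy}methyl)benzene
Conditions: NaH, PMBCl, n-Bu4NI (cat.), THF/DMF, 0 °C → rt
Reagents that add atoms: 4-methoxybenzyl chloride, COc1ccc(CCl)cc1
Why: Williamson etherification of the sodium alkoxide gives a non-volatile ether that can later be removed oxidatively without touching any silyl group.

Step 11
Reactants: 20 1-methoxy-4-({[(2R,3S)-3-methylpent-4-en-2-yl]oxy}methyl)benzene; 12 TMSE 3-bromo-5-[(2E)-4-(TBS-oxy)-3-methylbut-2-enyl]-4-(TIPS-oxy)benzoate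
Product: 22 TMSE 3-[(2E)-4-(TBS-oxy)-3-methylbut-2-enyl]-5-{(3S,4R)-4-[(4-methoxybenzyl)oxy]-3-methylpentyl}-4-(TIPS-oxy)benzoate, via B-alkyl-9-BBN 21 (not isolated)
Conditions: 9-BBN, THF, 0 °C → rt; then 12, Pd(dppf)Cl2·CH2Cl2 (5 mol %), AsPh3, aq. K3PO4, DMF, rt → 50 °C
Reagents that add atoms: none
Why: Anti-Markovnikov hydroboration puts boron on the terminal carbon, and the B-alkyl Suzuki–Miyaura coupling (zerovalent palladium, the dppf ligand suppressing β-hydride elimination) joins this primary alkyl group to the aryl bromide without involving the stereocentres.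

Step 12
Reactants: 22 TMSE 3-[(2E)-4-(TBS-oxy)-3-methylbut-2-enyl]-5-{(3S,4R)-4-[(4-methoxybenzyl)oxy]-3-methylpentyl}-4-(TIPS-oxy)benzoate
Product: 23 TMSE 3-[(2E)-4-(TBS-oxy)-3-methylbut-2-enyl]-5-[(3S,4R)-4-hydroxy-3-methylpentyl]-4-(TIPS-oxy)benzoate
Conditions: DDQ, CH2Cl2/pH 7 buffer, 0 °C → rt
Reagents that add atoms: none
Why: Oxidative PMB cleavage (hydride abstraction from the electron-rich benzyl ether, then hydrolysis) frees the secondary alcohol and spares the silyl ethers, the ester and the trisubstituted alkene.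

Step 13
Reactants: 23 TMSE 3-[(2E)-4-(TBS-oxy)-3-methylbut-2-enyl]-5-[(3S,4R)-4-hydroxy-3-methylpentyl]-4-(TIPS-oxy)benzoate
Product: 24 TMSE 3-[(2E)-4-(TBS-oxy)-3-methylbut-2-enyl]-5-[(3S)-3-methyl-4-oxopentyl]-4-(TIPS-oxy)benzoate
Conditions: Dess–Martin periodinane, CH2Cl2, 0 °C → rt
Reagents that add atoms: none
Why: Dess–Martin oxidation is non-basic, so the carbinol becomes the methyl ketone without epimerising the adjacent C3 methine.

Step 14
Reactants: 25 methyl 2-hydroxy-2-methylpropanoate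
Product: 26 methyl 2-methyl-2-(triethylsilyloxy)propanoate
Conditions: TESOTf, 2,6-lutidine, CH2Cl2, 0 °C
Reagents that add atoms: triethylsilyl trifluoromethanesulfonate, CC[Si](CC)(CC)OS(=O)(=O)C(F)(F)F
Why: A silyl triflate is reactive enough for the hindered tertiary alcohol and gives an ether stable to hydride and enolate chemistry.

Step 15
Reactants: 26 methyl 2-methyl-2-(triethylsilyloxy)propanoate
Product: 28 2-methyl-2-(triethylsilyloxy)propanal, via aluminium hemiacetal 27 (not isolated)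
Conditions: i-Bu2AlH, CH2Cl2, −78 °C; aq. KNaC4H4O6 (potassium sodium tartrate) work-up
Reagents that add atoms: none
Why: Partial ester reduction: the tetrahedral aluminium hemiacetal 27, stabilised by the α-silyloxy group, survives at −78 °C and releases the aldehyde only on work-up, so over-reduction is avoided.

Step 16
Reactants: 24 TMSE 3-[(2E)-4-(TBS-oxy)-3-methylbut-2-enyl]-5-[(3S)-3-methyl-4-oxopentyl]-4-(TIPS-oxy)benzoate; 28 2-methyl-2-(triethylsilyloxy)propanal
Product: 30 TMSE 3-[(2E)-4-(TBS-oxy)-3-methylbut-2-enyl]-5-[(3S)-6-hydroxy-3,7-dimethyl-4-oxo-7-(TES-oxy)octyl]-4-(TIPS-oxy)benzoate, via lithium enolate 29 (not isolated)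
Conditions: LiN(i-Pr)2, THF, −78 °C; then 28, −78 °C; AcOH quench at −78 °C
Reagents that add atoms: none
Why: Crossed aldol addition: the bulky amide base removes a methyl proton under kinetic control (the C3 methine is untouched, so its configuration holds) and the non-enolisable aldehyde 28 can act only as acceptor, the new carbinol centre forming as an inconsequential mixture.

Step 17
Reactants: 30 TMSE 3-[(2E)-4-(TBS-oxy)-3-methylbut-2-enyl]-5-[(3S)-6-hydroxy-3,7-dimethyl-4-oxo-7-(TES-oxy)octyl]-4-(TIPS-oxy)benzoate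
Product: 32 TMSE 3-[(2E)-4-(TBS-oxy)-3-methylbut-2-enyl]-5-[(3S,5E)-3,7-dimethyl-4-oxo-7-(TES-oxy)oct-5-enyl]-4-(TIPS-oxy)benzoate, via mesylate 31 (not isolated)
Conditions: MsCl, Et3N, CH2Cl2, 0 °C; then DBU, 0 °C → rt
Reagents that add atoms: none
Why: Mesylation followed by E1cB elimination through the C5 enolate gives the conjugated enone, E by thermodynamic preference next to the bulky quaternary carbon, while the less acidic C3 methine is not deprotonated by the amine bases at low temperature.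

Step 18
Reactants: 32 TMSE 3-[(2E)-4-(TBS-oxy)-3-methylbut-2-enyl]-5-[(3S,5E)-3,7-dimethyl-4-oxo-7-(TES-oxy)oct-5-enyl]-4-(TIPS-oxy)benzoate
Product: 33 4-hydroxy-3-[(2E)-4-hydroxy-3-methylbut-2-enyl]-5-[(3S,5E)-7-hydroxy-3,7-dimethyl-4-oxooct-5-enyl]benzoic acid (CNP0120226.2)
Conditions: TASF (8 equiv), DMF, 0 °C → rt; then AcOH
Reagents that add atoms: none
Why: Fluoride-induced desilylation: fluoride cleaves the three silyl ethers at silicon and triggers β-elimination of the TMSE ester (loss of ethylene and Me3SiF), freeing phenol, both alcohols and the acid in one non-hydrolytic operation.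

## Compound list

1 | methyl 3-bromo-4-hydroxybenzoate | COC(=O)c1ccc(O)c(Br)c1 | starting material
2 | allyl bromide (3-bromoprop-1-ene) | C=CCBr | starting material
3 | methyl 3-bromo-4-(prop-2-enyloxy)benzoate | COC(=O)c1ccc(OCC=C)c(Br)c1 | intermediate
4 | methyl 5-bromo-4-oxo-3-(prop-2-enyl)cyclohexa-1,5-diene-1-carboxylate (racemic Claisen dienone, not isolated) | COC(=O)C1=CC(CC=C)C(=O)C(Br)=C1 | intermediate
5 | methyl 3-bromo-4-hydroxy-5-(prop-2-enyl)benzoate | COC(=O)c1cc(Br)c(O)c(CC=C)c1 | intermediate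
6 | 3-bromo-4-hydroxy-5-(prop-2-enyl)benzoic acid | OC(=O)c1cc(Br)c(O)c(CC=C)c1 | intermediate
7 | 2-(trimethylsilyl)ethyl 3-bromo-4-hydroxy-5-(prop-2-enyl)benzoate | C[Si](C)(C)CCOC(=O)c1cc(Br)c(O)c(CC=C)c1 | intermediate
8 | 2-(trimethylsilyl)ethyl 3-bromo-5-(prop-2-enyl)-4-(triisopropylsilyloxy)benzoate | C[Si](C)(C)CCOC(=O)c1cc(Br)c(O[Si](C(C)C)(C(C)C)C(C)C)c(CC=C)c1 | intermediate
9 | methacrolein (2-methylprop-2-enal) | CC(=C)C=O | starting material
10 | 2-(trimethylsilyl)ethyl 3-bromo-5-[(2E)-3-methyl-4-oxobut-2-enyl]-4-(triisopropylsilyloxy)benzoate | C/C(=C\Cc1cc(C(=O)OCC[Si](C)(C)C)cc(Br)c1O[Si](C(C)C)(C(C)C)C(C)C)C=O | intermediate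
11 | 2-(trimethylsilyl)ethyl 3-bromo-5-[(2E)-4-hydroxy-3-methylbut-2-enyl]-4-(triisopropylsilyloxy)benzoate | C/C(=C\Cc1cc(C(=O)OCC[Si](C)(C)C)cc(Br)c1O[Si](C(C)C)(C(C)C)C(C)C)CO | intermediate
12 | 2-(trimethylsilyl)ethyl 3-bromo-5-[(2E)-4-(tert-butyldimethylsilyloxy)-3-methylbut-2-enyl]-4-(triisopropylsilyloxy)benzoate | C/C(=C\Cc1cc(C(=O)OCC[Si](C)(C)C)cc(Br)c1O[Si](C(C)C)(C(C)C)C(C)C)CO[Si](C)(C)C(C)(C)C | intermediate
13 | (E)-but-2-ene | C/C=C/C | starting material
14 | acetaldehyde | CC=O | starting material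
15 | (E)-but-2-enylpotassium (not isolated) | C/C=C/C[K] | intermediate
16 | potassium (E)-but-2-enyl(methoxy)bis(isopinocampheyl)borate, Ipc from (+)-α-pinene (not isolated) | [K+].C/C=C/C[B-](OC)([C@@H]1C[C@@H]2C[C@H]([C@H]1C)C2(C)C)[C@@H]1C[C@@H]2C[C@H]([C@H]1C)C2(C)C | intermediate
17 | (E)-but-2-enylbis(isopinocampheyl)borane (not isolated) | C/C=C/CB([C@@H]1C[C@@H]2C[C@H]([C@H]1C)C2(C)C)[C@@H]1C[C@@H]2C[C@H]([C@H]1C)C2(C)C | intermediate
18 | (2R,3S)-3-methylpent-4-en-2-yl bis(isopinocampheyl)borinate (not isolated) | C[C@@H](OB([C@@H]1C[C@@H]2C[C@H]([C@H]1C)C2(C)C)[C@@H]1C[C@@H]2C[C@H]([C@H]1C)C2(C)C)[C@@H](C)C=C | intermediate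
19 | (2R,3S)-3-methylpent-4-en-2-ol | C[C@@H](O)[C@@H](C)C=C | intermediate
20 | 1-methoxy-4-({[(2R,3S)-3-methylpent-4-en-2-yl]oxy}methyl)benzene | C[C@@H](OCc1ccc(OC)cc1)[C@@H](C)C=C | intermediate
21 | 9-{(3S,4R)-4-[(4-methoxybenzyl)oxy]-3-methylpentyl}-9-borabicyclo[3.3.1]nonane (not isolated) | C[C@@H](OCc1ccc(OC)cc1)[C@@H](C)CCB1C2CCCC1CCC2 | intermediate
22 | 2-(trimethylsilyl)ethyl 3-[(2E)-4-(tert-butyldimethylsilyloxy)-3-methylbut-2-enyl]-5-{(3S,4R)-4-[(4-methoxybenzyl)oxy]-3-methylpentyl}-4-(triisopropylsilyloxy)benzoate | C/C(=C\Cc1cc(C(=O)OCC[Si](C)(C)C)cc(CC[C@H](C)[C@@H](C)OCc2ccc(OC)cc2)c1O[Si](C(C)C)(C(C)C)C(C)C)CO[Si](C)(C)C(C)(C)C | intermediate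
23 | 2-(trimethylsilyl)ethyl 3-[(2E)-4-(tert-butyldimethylsilyloxy)-3-methylbut-2-enyl]-5-[(3S,4R)-4-hydroxy-3-methylpentyl]-4-(triisopropylsilyloxy)benzoate | C/C(=C\Cc1cc(C(=O)OCC[Si](C)(C)C)cc(CC[C@H](C)[C@@H](C)O)c1O[Si](C(C)C)(C(C)C)C(C)C)CO[Si](C)(C)C(C)(C)C | intermediate
24 | 2-(trimethylsilyl)ethyl 3-[(2E)-4-(tert-butyldimethylsilyloxy)-3-methylbut-2-enyl]-5-[(3S)-3-methyl-4-oxopentyl]-4-(triisopropylsilyloxy)benzoate | C/C(=C\Cc1cc(C(=O)OCC[Si](C)(C)C)cc(CC[C@H](C)C(C)=O)c1O[Si](C(C)C)(C(C)C)C(C)C)CO[Si](C)(C)C(C)(C)C | intermediate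
25 | methyl 2-hydroxy-2-methylpropanoate | COC(=O)C(C)(C)O | starting material
26 | methyl 2-methyl-2-(triethylsilyloxy)propanoate | COC(=O)C(C)(C)O[Si](CC)(CC)CC | intermediate
27 | [1-methoxy-2-methyl-2-(triethylsilyloxy)propoxy]bis(2-methylpropyl)aluminium (not isolated) | COC(O[Al](CC(C)C)CC(C)C)C(C)(C)O[Si](CC)(CC)CC | intermediate
28 | 2-methyl-2-(triethylsilyloxy)propanal | O=CC(C)(C)O[Si](CC)(CC)CC | intermediate
29 | lithium enolate of 24 on the methyl side, (3S)-configured, CH2=C(OLi) terminus (not isolated) | C/C(=C\Cc1cc(C(=O)OCC[Si](C)(C)C)cc(CC[C@H](C)C(=C)O[Li])c1O[Si](C(C)C)(C(C)C)C(C)C)CO[Si](C)(C)C(C)(C)C | intermediate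
30 | 2-(trimethylsilyl)ethyl 3-[(2E)-4-(tert-butyldimethylsilyloxy)-3-methylbut-2-enyl]-5-[(3S)-6-hydroxy-3,7-dimethyl-4-oxo-7-(triethylsilyloxy)octyl]-4-(triisopropylsilyloxy)benzoate (both C6 epimers) | C/C(=C\Cc1cc(C(=O)OCC[Si](C)(C)C)cc(CC[C@H](C)C(=O)CC(O)C(C)(C)O[Si](CC)(CC)CC)c1O[Si](C(C)C)(C(C)C)C(C)C)CO[Si](C)(C)C(C)(C)C | intermediate
31 | C6 methanesulfonate of 30 (not isolated) | C/C(=C\Cc1cc(C(=O)OCC[Si](C)(C)C)cc(CC[C@H](C)C(=O)CC(OS(C)(=O)=O)C(C)(C)O[Si](CC)(CC)CC)c1O[Si](C(C)C)(C(C)C)C(C)C)CO[Si](C)(C)C(C)(C)C | intermediate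
32 | 2-(trimethylsilyl)ethyl 3-[(2E)-4-(tert-butyldimethylsilyloxy)-3-methylbut-2-enyl]-5-[(3S,5E)-3,7-dimethyl-4-oxo-7-(triethylsilyloxy)oct-5-enyl]-4-(triisopropylsilyloxy)benzoate | C/C(=C\Cc1cc(C(=O)OCC[Si](C)(C)C)cc(CC[C@H](C)C(=O)/C=C/C(C)(C)O[Si](CC)(CC)CC)c1O[Si](C(C)C)(C(C)C)C(C)C)CO[Si](C)(C)C(C)(C)C | intermediate
33 | 4-hydroxy-3-[(2E)-4-hydroxy-3-methylbut-2-enyl]-5-[(3S,5E)-7-hydroxy-3,7-dimethyl-4-oxooct-5-enyl]benzoic acid | C/C(=C\Cc1cc(C(=O)O)cc(CC[C@H](C)C(=O)/C=C/C(C)(C)O)c1O)CO | target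

## Summary

Total step count: 18. Longest linear sequence: 14 steps (steps 1–8, 11–13, 16–18); the alkene arm (steps 9–10) and the aldehyde arm (steps 14–15) are side branches.

Three steps most likely to fail:

Step 11 (B-alkyl Suzuki coupling at a bromide flanked by the bulky TIPS ether; risk of slow transmetalation and protodebromination). The fallback replaces the borane by an organozinc and sets out from 20. Hydroboration of 20 with 9-BBN through the same borane 21, then NaOH/H2O2 oxidation, gives (3S,4R)-4-[(4-methoxybenzyl)oxy]-3-methylpentan-1-ol F1. I2, PPh3 and imidazole in CH2Cl2 convert it into 1-({[(2R,3S)-5-iodo-3-methylpentan-2-yl]oxy}methyl)-4-methoxybenzene F2. Zinc dust and LiCl in THF at 40 °C insert to give {(3S,4R)-4-[(4-methoxybenzyl)oxy]-3-methylpentyl}zinc iodide F3. A Negishi coupling of F3 with 12 (Pd(OAc)2, SPhos, THF, rt → 50 °C) comes back to the route at 22.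

Step 17 (base-mediated elimination next to an epimerisable α-methyl ketone; risk of C3 epimerisation or sluggish elimination of the hindered mesylate). The fallback sets out from 30 and avoids base altogether. Burgess reagent (methyl N-(triethylammoniosulfonyl)carbamate) in benzene at rt converts the carbinol into the triethylammonium N-(methoxycarbonyl)sulfamate ester of 30 F4. On warming to 50 °C, F4 undergoes a thermal syn-elimination (the only β-hydrogens are on C5) and comes back to the route at 32.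

Step 18 (four fluoride-labile groups removed at once by basic fluoride in the presence of the enone and the α-stereocentre; risk of epimerisation or incomplete ester cleavage). The fallback sets out from 32 and unmasks in two orthogonal stages. HF·pyridine buffered with pyridine in THF (0 °C → rt) removes the TBS and TES ethers under acidic conditions, with no alkoxide formed, and gives 2-(trimethylsilyl)ethyl 3-[(2E)-4-hydroxy-3-methylbut-2-enyl]-5-[(3S,5E)-7-hydroxy-3,7-dimethyl-4-oxooct-5-enyl]-4-(triisopropylsilyloxy)benzoate F5. A short treatment of F5 with TASF (3 equiv) in DMF at 0 °C then cleaves only the aryl TIPS ether and the TMSE ester, generating just the weakly basic phenoxide and carboxylate, and comes back to the route at 33.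

## Further compounds

F1 | step 11 | (3S,4R)-4-[(4-methoxybenzyl)oxy]-3-methylpentan-1-ol | C[C@@H](OCc1ccc(OC)cc1)[C@@H](C)CCO
F2 | step 11 | 1-({[(2R,3S)-5-iodo-3-methylpentan-2-yl]oxy}methyl)-4-methoxybenzene | C[C@@H](OCc1ccc(OC)cc1)[C@@H](C)CCI
F3 | step 11 | {(3S,4R)-4-[(4-methoxybenzyl)oxy]-3-methylpentyl}zinc iodide | C[C@@H](OCc1ccc(OC)cc1)[C@@H](C)CC[Zn]I
F4 | step 17 | triethylammonium N-(methoxycarbonyl)sulfamate ester of 30 at the C6 oxygen | C/C(=C\Cc1cc(C(=O)OCC[Si](C)(C)C)cc(CC[C@H](C)C(=O)CC(OS(=O)(=O)[N-]C(=O)OC)C(C)(C)O[Si](CC)(CC)CC)c1O[Si](C(C)C)(C(C)C)C(C)C)CO[Si](C)(C)C(C)(C)C.CC[NH+](CC)CC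
F5 | step 18 | 2-(trimethylsilyl)ethyl 3-[(2E)-4-hydroxy-3-methylbut-2-enyl]-5-[(3S,5E)-7-hydroxy-3,7-dimethyl-4-oxooct-5-enyl]-4-(triisopropylsilyloxy)benzoate | C/C(=C\Cc1cc(C(=O)OCC[Si](C)(C)C)cc(CC[C@H](C)C(=O)/C=C/C(C)(C)O)c1O[Si](C(C)C)(C(C)C)C(C)C)CO
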